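## The problem

Target 20 consists of two fully substituted phloroglucinol-type benzene rings joined by a single methylene carbon, which links C5 of ring A to C1′ of ring B. Ring A carries a butyryl group at C1, hydroxyls at C2, C4 and C6 and a methyl group at C3. Ring B carries a propanoyl group at C3′, hydroxyls at C2′ and C4′, a methyl group at C5′ and the only methyl ether of the molecule at C6′, para to the propanoyl carbonyl. There is no stereocentre, so the problem is purely regiochemical: twelve ring positions must receive the right substituents and exactly one oxygen out of six must end up methylated. Any temporary ether on ring A must therefore be removable under conditions that cannot touch an aryl methyl ether. The fragile element is the diarylmethane flanked by four oxygens: hot alkali and strong acid open or scramble it through ipso-protonation of the electron-rich ring, and the free polyphenol is easily oxidised, so the end of the route must be short and mild. The feature that invites a ring synthesis is that ring A is a tautomer of a cyclohexane-1,3,5-trione. C1–C2–C3 with the C3 methyl is the carbon chain of butanone, and C4–C5–C6 is a malonyl unit whose central carbon C5 is the atom that bears the bridge, so ring A can be closed by two C-acylations with ring B already attached.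

## Retrosynthesis

**20 from 19.** The last cut removes three O–C bonds: the benzyl groups on O2′ and O4′ and an isopropyl group on O2 of ring A. A methyl cap on O2 would leave two aryl methyl ethers to be told apart at the end. The butyryl carbonyl would already be hydrogen-bonded to the C6 hydroxyl, so chelation-controlled demethylation would have no handle. A benzyl cap would allow hydrogenolysis but is the cap most easily lost to chloride during ring formation. A secondary alkyl cap resists SN2 dealkylation in the ring closure and ionises under a boron trihalide at low temperature, where a methyl ether without a chelating neighbour stays. Precursor 19 is no simpler in skeleton, but it is less polar and not air-sensitive. The forward step must cleave benzylic and secondary alkyl–oxygen bonds and no methyl–oxygen bond.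

**19 from 16 and 17.** The C1–carbonyl bond is cut, giving ring A with C1 unsubstituted (16) and butyronitrile 17. C1 is the only aromatic C–H of the whole molecule, so regiochemistry is not in question. Carrying the butyryl group through the ring synthesis instead would require the mono-enol ether of a 1,3-diketone as nucleophile, which is far less reactive and has a regiochemical problem of its own. The cut removes four carbons. The forward reaction must be an acylation mild enough for the bridge and the ethers, which points to a nitrile-based acylation at 0 °C.

**16 from 12 and 14 (key disconnection).** C1–C6 and C3–C4 are cut, unfolding ring A into 2-isopropoxybut-1-ene 14 and the benzylmalonyl dichloride 12. The neighbouring cut at the bridge (C5–CH2) is the conventional union of two preformed phloroglucinols; it is kept as the fallback. The ring cut is preferred as the main line because the substitution pattern of ring A then follows from connectivity, not from the selectivity of an aromatic substitution. The C3 methyl comes from the ethyl group of 14, the bridge on C5 from the malonyl carbon, and O2 is distinguished from O4 and O6 as an ether at the moment the ring forms. Any other three-plus-three split would need a ketone carrying ring B on its α-carbon. Precursor 12 holds only ring B and 14 is a seven-carbon enol ether. The forward reaction must acylate both α-carbons of the enol ether at carbon, the second time intramolecularly, while the capped oxygen stays out of the closure.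

**14 from 13.** The C=CH2 bond is cut back to the carbonyl of isopropyl propanoate 13. Ester methylenation gives only the 1-ene with the secondary alkoxy group already in place. Cracking a ketal of butanone would not install a secondary alkoxy group cleanly. The forward step must tolerate an acid-sensitive, volatile product.

**12 from 7 and 8.** The two C–Cl bonds lead back to malonic acid 11, the ester C–O bonds to diester 10, and the benzylic C–C bond, through alkylidene malonate 9, to aldehyde 7 and diethyl malonate 8. Alkylating 8 with a benzylic halide is the neighbouring option, but a 2,4,6-trialkoxybenzyl halide is too labile to handle and dialkylation would intrude. The condensation route starts from a stable aldehyde. The forward steps must condense a hindered aldehyde, reduce the alkene without touching the ketone, and free the diacid without decarboxylation.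

**7 from 1 and 2.** The benzyl ethers are removed to give 6, the formyl carbon to give 4, the methyl ether to give 3, and the acyl bond to give 2,4,6-trihydroxytoluene 1 and propionyl chloride 2. Methylation is placed at the ketone stage because only then is one hydroxyl, the one para to the carbonyl, free of a hydrogen bond. Formylation then has a single carbon left to attack. Benzylation comes last, so that no free phenol can later lactonise onto the malonyl unit.

## Roads not taken

**Alternative 1:** The cut lies inside ring B at C3′–C4′. Ring B is unfolded to a tetraketide masked as 4-methoxy-3-methyl-6-(2-oxobutyl)-5-[2,4,6-tris(benzyloxy)-3-methylbenzyl]pyran-2-one A2. In the forward key step Mg(OMe)2 opens the lactone of A2 to an ester, and the methylene between the two ketones closes onto that ester in a Claisen condensation. This gives 1-[2,6-dihydroxy-4-methoxy-3-methyl-5-(2,4,6-tris(benzyloxy)-3-methylbenzyl)phenyl]propan-1-one A1.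
- Merits: the methoxy group is placed by the pyrone C4 oxygen, which is better than the partial methylation of the chosen plan. The ring closure is mild and needs no acid chloride. The final deprotection would be a clean hydrogenolysis.
- Weak points: A2 is a tetrasubstituted pyrone whose assembly needs benzylation at C5 and acylation of a C6 methyl group, each of uncertain regiochemistry. The opened chain can partition between Claisen and aldol closure. Ring A of A1 arrives as a tribenzyl ether, so A1 must still be butyrylated at a carbon flanked by two benzyloxy groups.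
- Comparison: the chosen plan sets against this a key precursor reachable in eight conventional steps and a closure that builds the more heavily oxygenated ring A with the bridge already attached.

**Alternative 2:** The cuts are C4′–C5′ and C2′–C3′ of ring B. The diene 1,3-dimethoxy-2-[2,4,6-tris(benzyloxy)-3-methylbenzyl]-1-(trimethylsiloxy)penta-1,3-diene A4 adds to 1-ethoxypent-1-yn-3-one A5, and loss of the alcohol aromatises the adduct. The product is 1-[2-ethoxy-6-hydroxy-4-methoxy-3-methyl-5-(2,4,6-tris(benzyloxy)-3-methylbenzyl)phenyl]propan-1-one A3.
- Merits: the route is convergent, the regiochemistry follows from the polarity of both partners, the propanoyl group comes with the ynone, and no acid is set free. On this last point it is gentler than the chosen plan.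
- Weak points: A4 is a tetrasubstituted diene with a bulky group at C2 and a substituted terminus, and A5 is a donor-substituted and therefore sluggish dienophile. The C4′ ethyl ether of A3 must later be cleaved beside the C6′ methyl ether while the C2′ hydroxyl already holds the carbonyl. This is exactly the ether differentiation that the chosen plan avoids with its isopropyl cap. Ring A of A3 still lacks the butyryl group.
- Comparison: the chosen plan answers with simpler precursors and with an end game in which the two kinds of ether differ in mechanism of cleavage.

**Alternative 3:** The cuts are the two bonds at the butyryl carbonyl. The aryl iodide 1-[2,6-bis(benzyloxy)-4-methoxy-3-methyl-5-(2,4,6-tris(benzyloxy)-3-iodo-5-methylbenzyl)phenyl]propan-1-one A7, carbon monoxide A9 and B-propyl-9-borabicyclo[3.3.1]nonane A8 are joined by the zerovalent palladium complex Pd(PPh3)4 with K3PO4. The product is the pentabenzyl ether 1-{2,4,6-tris(benzyloxy)-3-[2,4-bis(benzyloxy)-6-methoxy-5-methyl-3-propanoylbenzyl]-5-methylphenyl}butan-1-one A6.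
- Merits: the butyryl group is installed under neutral conditions with regiochemistry fixed by the iodide, and A6 is one hydrogenolysis away from the target. For this single bond construction it is probably more reliable than the nitrile acylation of the chosen plan, which is why it is kept there as a fallback.
- Weak points: the key step builds neither a ring nor the bridge. The whole skeletal problem is moved into the synthesis of A7, which needs a union of two phloroglucinols, five benzylations of hindered phenols and an iodination. The iodide sits between two benzyloxy groups, so direct coupling of A7 with A8 without insertion of A9 can compete.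
- Comparison: the chosen plan spends its key step on creating ring A and its substitution pattern, not on a late decoration.

Key step: step 10

Remark on the chemistry: the target has no stereocentre. Intermediate 15 is racemic at its malonyl carbon, which becomes an aromatic carbon. Ring A is numbered C1–C6 and ring B C1′–C6′ as above.

## Route

Step 1
Reactants: 1 2,4,6-trihydroxytoluene; 2 propionyl chloride
Product: 3 1-(2,4,6-trihydroxy-3-methylphenyl)propan-1-one
Conditions: AlCl3, PhNO2/CH2Cl2, 0 °C to 40 °C; aq. HCl
Reagents that add atoms: none
Why: Friedel–Crafts C-acylation of a phloroglucinol; the two free ring carbons of 1 are equivalent by symmetry and the first acyl group deactivates the ring against a second.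

Step 2
Reactants: 3
Product: 4 1-(2,6-dihydroxy-4-methoxy-3-methylphenyl)propan-1-one
Conditions: Me2SO4 (1.0 equiv), K2CO3 (1.0 equiv), acetone, rt
Reagents that add atoms: dimethyl sulfate, COS(=O)(=O)OC
Why: Williamson O-methylation under limiting base; the hydroxyl para to the ketone is the most acidic and the only one not hydrogen-bonded to the carbonyl, so it should react first, and one equivalent of reagent limits further methylation.

Step 3
Reactants: 4
Product: 6 2,4-dihydroxy-6-methoxy-5-methyl-3-propanoylbenzaldehyde, via aryl iminium chloride 5 (not isolated)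
Conditions: POCl3, DMF, MeCN, 0 °C to rt; then H2O, 50 °C
Reagents that add atoms: N,N-dimethylformamide, CN(C)C=O; water, O
Why: Vilsmeier–Haack formylation at the single free ring carbon, which is activated by three oxygens; the iminium salt 5 is hydrolysed to the aldehyde on aqueous warming.

Step 4
Reactants: 6
Product: 7 2,4-bis(benzyloxy)-6-methoxy-5-methyl-3-propanoylbenzaldehyde
Conditions: BnBr, K2CO3, DMF, 60 °C
Reagents that add atoms: benzyl bromide, BrCc1ccccc1
Why: Williamson benzylation; warm K2CO3 in DMF breaks the hydrogen bonds of both hydroxyls to the flanking carbonyls, and the polar aprotic medium favours O- over C-alkylation on the fully substituted ring.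

Step 5
Reactants: 7; 8 diethyl malonate
Product: 9 diethyl 2-{[2,4-bis(benzyloxy)-6-methoxy-5-methyl-3-propanoylphenyl]methylidene}malonate
Conditions: TiCl4, pyridine, THF, 0 °C to rt
Reagents that add atoms: none
Why: Knoevenagel condensation under Lehnert conditions, which drive hindered and electron-rich benzaldehydes to the alkylidene malonate; the ketone between two benzyloxy groups is too shielded to condense, and TiCl4 complexed by THF and pyridine should leave the benzyl ethers alone.

Step 6
Reactants: 9
Product: 10 diethyl 2-[2,4-bis(benzyloxy)-6-methoxy-5-methyl-3-propanoylbenzyl]malonate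
Conditions: NaBH4, EtOH/THF, 0 °C
Reagents that add atoms: none
Why: Conjugate reduction of an alkylidene malonate by borohydride, which at 0 °C is much faster than attack on the aryl ketone, twisted out of the ring plane and flanked by two benzyloxy groups.

Step 7
Reactants: 10
Product: 11 2-[2,4-bis(benzyloxy)-6-methoxy-5-methyl-3-propanoylbenzyl]malonic acid
Conditions: KOH, EtOH/H2O, rt to 40 °C; then aq. HCl, 0 °C
Reagents that add atoms: potassium hydroxide, [K+].[OH-]
Why: Saponification of both ethyl esters by acyl–oxygen cleavage; cold acidification frees the substituted malonic acid, which loses CO2 only on strong heating.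

Step 8
Reactants: 11
Product: 12 2-[2,4-bis(benzyloxy)-6-methoxy-5-methyl-3-propanoylbenzyl]malonyl dichloride
Conditions: (COCl)2, DMF (cat.), CH2Cl2, 0 °C to rt; concentrated and used at once
Reagents that add atoms: oxalyl chloride, ClC(=O)C(=O)Cl
Why: Acid chloride formation through the catalytic chloroiminium species; all by-products are gases, and benzyl ethers and the hindered ketone are inert at room temperature.

Step 9
Reactants: 13 isopropyl propanoate
Product: 14 2-isopropoxybut-1-ene
Conditions: Cp2TiMe2, THF, 65 °C, dark; pentane, filtration through basic Al2O3, distillation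
Reagents that add atoms: bis(cyclopentadienyl)dimethyltitanium Cp2TiMe2, C[Ti](C)(C1C=CC=C1)C1C=CC=C1
Why: Petasis methylenation of an ester; Cp2TiMe2 loses methane to the titanium methylidene, which adds to the ester carbonyl and cycloreverts to the enol ether, giving only the 1-ene.

Step 10
Reactants: 12; 14
Product: 16 2-[2,4-bis(benzyloxy)-6-methoxy-5-methyl-3-propanoylbenzyl]-5-isopropoxy-4-methylbenzene-1,3-diol, via open-chain enone acid chloride 15 (not isolated)
Conditions: Et2O, −20 °C to rt; 14 (1.3 equiv) added slowly to 12; no base; then aq. NaHCO3
Reagents that add atoms: none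
Why: Effenberger-type double C-acylation: the terminal carbon of enol ether 14 attacks one acid chloride of 12 (or the chlorocarbonyl ketene formed from it by loss of HCl), forming C1–C6, and the oxocarbenium ion loses a proton to give the β-isopropoxy enone 15. Enolisation of 15 toward its ethyl group gives a dienol ether whose C3 attacks the second acid chloride, forming C3–C4 in a 6-(enolendo)-exo-trig closure, which is an allowed mode for enol-type nucleophiles. Loss of the second HCl and two enolisations of the resulting 5-isopropoxycyclohex-5-ene-1,3-dione give the aromatic ring, which makes the sequence irreversible. The closest known reaction type is the formation of phloroglucinol monoalkyl ethers and of bicyclo[3.3.1]nonane-2,4,9-triones from enol ethers and malonyl dichlorides. No stereocentre is formed. The step needs C- over O-acylation in the closure: the former ketone oxygen can acylate only after losing its cap, and a secondary alkyl group resists SN2 removal by chloride better than methyl or benzyl, which should hold back the 4-hydroxy-2-pyrone. It also needs intra- over intermolecular second acylation: slow addition of 14 to 12 keeps free enol ether scarce, so the second acid chloride meets its own γ-carbon. The ring B ketone, buried between two benzyloxy groups, and the aryl ethers should not be acylated at these temperatures.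

Step 11
Reactants: 16; 17 butyronitrile
Product: 19 1-{3-[2,4-bis(benzyloxy)-6-methoxy-5-methyl-3-propanoylbenzyl]-2,4-dihydroxy-6-isopropoxy-5-methylphenyl}butan-1-one, via ketiminium chloride 18 (not isolated)
Conditions: ZnCl2, HCl (g), Et2O, 0 °C; then H2O/THF, 60 °C
Reagents that add atoms: water, O
Why: Houben–Hoesch acylation; the activated nitrile attacks C1, the only unsubstituted aromatic carbon of 16, on the ring carrying three oxygens, and the ketiminium salt 18 is hydrolysed to the ketone. The low temperature and the mild ZnCl2 should spare the benzyl and isopropyl ethers.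

Step 12
Reactants: 19
Product: 20 1-{3-[2,4-dihydroxy-6-methoxy-5-methyl-3-propanoylbenzyl]-2,4,6-trihydroxy-5-methylphenyl}butan-1-one
Conditions: BCl3, C6HMe5, CH2Cl2, −78 to 0 °C; MeOH
Reagents that add atoms: none
Why: Lewis acid dealkylation; BCl3 cleaves aryl benzyl and aryl isopropyl ethers at low temperature through stabilised benzylic and secondary carbocations, whereas the ring B methyl ether, para to its carbonyl and without a chelating neighbour, could only go by SN2 attack on methyl and should stay. Pentamethylbenzene traps the benzyl cations.

## Compound list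

1 | 2,4,6-trihydroxytoluene | Cc1c(O)cc(O)cc1O | starting material
2 | propionyl chloride | CCC(=O)Cl | starting material
3 | 1-(2,4,6-trihydroxy-3-methylphenyl)propan-1-one | CCC(=O)c1c(O)cc(O)c(C)c1O | intermediate
4 | 1-(2,6-dihydroxy-4-methoxy-3-methylphenyl)propan-1-one | CCC(=O)c1c(O)cc(OC)c(C)c1O | intermediate
5 | N-[(2,4-dihydroxy-6-methoxy-5-methyl-3-propanoylphenyl)methylidene]-N-methylmethanaminium chloride | CCC(=O)c1c(O)c(C=[N+](C)C)c(OC)c(C)c1O.[Cl-] | intermediate (not isolated)
6 | 2,4-dihydroxy-6-methoxy-5-methyl-3-propanoylbenzaldehyde | CCC(=O)c1c(O)c(C=O)c(OC)c(C)c1O | intermediate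
7 | 2,4-bis(benzyloxy)-6-methoxy-5-methyl-3-propanoylbenzaldehyde | CCC(=O)c1c(OCc2ccccc2)c(C=O)c(OC)c(C)c1OCc1ccccc1 | intermediate
8 | diethyl malonate | CCOC(=O)CC(=O)OCC | starting material
9 | diethyl 2-{[2,4-bis(benzyloxy)-6-methoxy-5-methyl-3-propanoylphenyl]methylidene}malonate | CCOC(=O)C(=Cc1c(OCc2ccccc2)c(C(=O)CC)c(OCc2ccccc2)c(C)c1OC)C(=O)OCC | intermediate
10 | diethyl 2-[2,4-bis(benzyloxy)-6-methoxy-5-methyl-3-propanoylbenzyl]malonate | CCOC(=O)C(Cc1c(OCc2ccccc2)c(C(=O)CC)c(OCc2ccccc2)c(C)c1OC)C(=O)OCC | intermediate
11 | 2-[2,4-bis(benzyloxy)-6-methoxy-5-methyl-3-propanoylbenzyl]malonic acid | OC(=O)C(Cc1c(OCc2ccccc2)c(C(=O)CC)c(OCc2ccccc2)c(C)c1OC)C(=O)O | intermediate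
12 | 2-[2,4-bis(benzyloxy)-6-methoxy-5-methyl-3-propanoylbenzyl]malonyl dichloride | ClC(=O)C(Cc1c(OCc2ccccc2)c(C(=O)CC)c(OCc2ccccc2)c(C)c1OC)C(=O)Cl | intermediate
13 | isopropyl propanoate | CCC(=O)OC(C)C | starting material
14 | 2-isopropoxybut-1-ene | C=C(CC)OC(C)C | intermediate
15 | (E)-2-[2,4-bis(benzyloxy)-6-methoxy-5-methyl-3-propanoylbenzyl]-5-isopropoxy-3-oxohept-4-enoyl chloride (racemic at C2) | CC/C(OC(C)C)=C\C(=O)C(Cc1c(OCc2ccccc2)c(C(=O)CC)c(OCc2ccccc2)c(C)c1OC)C(=O)Cl | intermediate (not isolated)
16 | 2-[2,4-bis(benzyloxy)-6-methoxy-5-methyl-3-propanoylbenzyl]-5-isopropoxy-4-methylbenzene-1,3-diol | CC(C)Oc1cc(O)c(Cc2c(OCc3ccccc3)c(C(=O)CC)c(OCc3ccccc3)c(C)c2OC)c(O)c1C | intermediate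
17 | butyronitrile | CCCC#N | starting material
18 | 1-{3-[2,4-bis(benzyloxy)-6-methoxy-5-methyl-3-propanoylbenzyl]-2,4-dihydroxy-6-isopropoxy-5-methylphenyl}butan-1-iminium chloride | CCCC(=[NH2+])c1c(OC(C)C)c(C)c(O)c(Cc2c(OCc3ccccc3)c(C(=O)CC)c(OCc3ccccc3)c(C)c2OC)c1O.[Cl-] | intermediate (not isolated)
19 | 1-{3-[2,4-bis(benzyloxy)-6-methoxy-5-methyl-3-propanoylbenzyl]-2,4-dihydroxy-6-isopropoxy-5-methylphenyl}butan-1-one | CCCC(=O)c1c(OC(C)C)c(C)c(O)c(Cc2c(OCc3ccccc3)c(C(=O)CC)c(OCc3ccccc3)c(C)c2OC)c1O | intermediate
20 | 1-{3-[2,4-dihydroxy-6-methoxy-5-methyl-3-propanoylbenzyl]-2,4,6-trihydroxy-5-methylphenyl}butan-1-one | CCCC(=O)c1c(O)c(C)c(O)c(Cc2c(O)c(C(=O)CC)c(O)c(C)c2OC)c1O | target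

## Step count and risk

Total: 12 steps. Longest linear sequence: 11 steps (steps 1–8, then 10–12); step 9 is a one-step side branch.

**Step 10 (key step).** Chloride may dealkylate the oxocarbenium or vinylogous ester oxygen, after which that oxygen acylates and the closure goes to a pyranone. A second molecule of enol ether may also capture the remaining acid chloride before the ring closes, and the acid set free may consume enol ether. The fallback gives up the ring construction and joins two preformed rings at the bridge. It sets out from 7, which NaBH4 at low temperature should reduce at the aldehyde only to 1-[2,6-bis(benzyloxy)-3-(hydroxymethyl)-4-methoxy-5-methylphenyl]propan-1-one F1. Separately, 1 is acylated with butyryl chloride and AlCl3 to 1-(2,4,6-trihydroxy-3-methylphenyl)butan-1-one F2. Acid-catalysed Friedel–Crafts benzylation of F2 by F1 (TsOH, CH2Cl2, rt) at its only free ring carbon gives 1-{3-[2,4-bis(benzyloxy)-6-methoxy-5-methyl-3-propanoylbenzyl]-2,4,6-trihydroxy-5-methylphenyl}butan-1-one F3. Hydrogenolysis (H2, Pd/C, EtOAc) rejoins the route at 20.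

**Step 11.** The HCl-saturated medium may protonate ring A at C5 and let the bridge migrate or break. Benzyl ethers may be partly lost, and the nitrile may add at phenol oxygen instead of carbon. The fallback avoids acid altogether and sets out from 16. Benzylation (BnBr, K2CO3, DMF) gives 1-{2,6-bis(benzyloxy)-3-[2,6-bis(benzyloxy)-4-isopropoxy-3-methylbenzyl]-4-methoxy-5-methylphenyl}propan-1-one F4. Iodination at C1 with N-iodosuccinimide in MeCN gives 1-{2,6-bis(benzyloxy)-3-[2,6-bis(benzyloxy)-3-iodo-4-isopropoxy-5-methylbenzyl]-4-methoxy-5-methylphenyl}propan-1-one F5. Carbonylative Suzuki–Miyaura coupling with B-propyl-9-borabicyclo[3.3.1]nonane A8 under carbon monoxide A9, using the zerovalent palladium complex Pd(PPh3)4 and K3PO4, gives 1-{2,4-bis(benzyloxy)-3-[2,4-bis(benzyloxy)-6-methoxy-5-methyl-3-propanoylbenzyl]-6-isopropoxy-5-methylphenyl}butan-1-one F6. The conditions of step 12 then remove four benzyl groups and the isopropyl group and rejoin the route at 20.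

**Step 12.** The twisted ring B methyl ether, flanked by two carbon substituents, may be cleaved competitively. The isopropyl group may be lost incompletely, or the Lewis acid may cause bridge migration. The fallback sets out from 19 and separates the two deprotections. Hydrogenolysis (H2, Pd/C, EtOAc) removes both benzyl ethers under neutral conditions to give 1-{3-[2,4-dihydroxy-6-methoxy-5-methyl-3-propanoylbenzyl]-2,4-dihydroxy-6-isopropoxy-5-methylphenyl}butan-1-one F7. A brief treatment with AlCl3 in CH2Cl2 at 0 °C, which is selective for aryl isopropyl over unchelated aryl methyl ethers, rejoins the route at 20.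

**Step 8.** An ortho ether oxygen of ring B may attack one acid chloride with loss of its benzyl group (lactonisation to a chroman-2-one). The acid released may also promote decarboxylation or ketene dimerisation on standing. The fallback sets out from 11 and avoids free acid. Silylation with N,O-bis(trimethylsilyl)acetamide gives bis(trimethylsilyl) 2-[2,4-bis(benzyloxy)-6-methoxy-5-methyl-3-propanoylbenzyl]malonate F8. Oxalyl chloride with catalytic DMF then converts F8 under neutral conditions, rejoining the route at 12.

**Step 2.** Methylation may run on to a second hydroxyl or start at a chelated one, giving regioisomers that are hard to separate. The fallback sets out from 3 and replaces selective alkylation by selective dealkylation. Exhaustive methylation (excess Me2SO4, K2CO3, acetone, reflux) gives 1-(2,4,6-trimethoxy-3-methylphenyl)propan-1-one F9. AlCl3 in chlorobenzene at 80 °C then cleaves the two methyl ethers ortho to the carbonyl by chelation and leaves the para one, rejoining the route at 4.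

## Further compounds

F1 | step 10 | 1-[2,6-bis(benzyloxy)-3-(hydroxymethyl)-4-methoxy-5-methylphenyl]propan-1-one | CCC(=O)c1c(OCc2ccccc2)c(CO)c(OC)c(C)c1OCc1ccccc1
F2 | step 10 | 1-(2,4,6-trihydroxy-3-methylphenyl)butan-1-one | CCCC(=O)c1c(O)cc(O)c(C)c1O
F3 | step 10 | 1-{3-[2,4-bis(benzyloxy)-6-methoxy-5-methyl-3-propanoylbenzyl]-2,4,6-trihydroxy-5-methylphenyl}butan-1-one | CCCC(=O)c1c(O)c(C)c(O)c(Cc2c(OCc3ccccc3)c(C(=O)CC)c(OCc3ccccc3)c(C)c2OC)c1O
F4 | step 11 | 1-{2,6-bis(benzyloxy)-3-[2,6-bis(benzyloxy)-4-isopropoxy-3-methylbenzyl]-4-methoxy-5-methylphenyl}propan-1-one | CC(C)Oc1cc(OCc2ccccc2)c(Cc2c(OCc3ccccc3)c(C(=O)CC)c(OCc3ccccc3)c(C)c2OC)c(OCc2ccccc2)c1C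
F5 | step 11 | 1-{2,6-bis(benzyloxy)-3-[2,6-bis(benzyloxy)-3-iodo-4-isopropoxy-5-methylbenzyl]-4-methoxy-5-methylphenyl}propan-1-one | CC(C)Oc1c(I)c(OCc2ccccc2)c(Cc2c(OCc3ccccc3)c(C(=O)CC)c(OCc3ccccc3)c(C)c2OC)c(OCc2ccccc2)c1C
F6 | step 11 | 1-{2,4-bis(benzyloxy)-3-[2,4-bis(benzyloxy)-6-methoxy-5-methyl-3-propanoylbenzyl]-6-isopropoxy-5-methylphenyl}butan-1-one | CCCC(=O)c1c(OC(C)C)c(C)c(OCc2ccccc2)c(Cc2c(OCc3ccccc3)c(C(=O)CC)c(OCc3ccccc3)c(C)c2OC)c1OCc1ccccc1
F7 | step 12 | 1-{3-[2,4-dihydroxy-6-methoxy-5-methyl-3-propanoylbenzyl]-2,4-dihydroxy-6-isopropoxy-5-methylphenyl}butan-1-one | CCCC(=O)c1c(OC(C)C)c(C)c(O)c(Cc2c(O)c(C(=O)CC)c(O)c(C)c2OC)c1O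
F8 | step 8 | bis(trimethylsilyl) 2-[2,4-bis(benzyloxy)-6-methoxy-5-methyl-3-propanoylbenzyl]malonate | C[Si](C)(C)OC(=O)C(Cc1c(OCc2ccccc2)c(C(=O)CC)c(OCc2ccccc2)c(C)c1OC)C(=O)O[Si](C)(C)C
F9 | step 2 | 1-(2,4,6-trimethoxy-3-methylphenyl)propan-1-one | CCC(=O)c1c(OC)cc(OC)c(C)c1OC
A1 | alternative 1 | 1-[2,6-dihydroxy-4-methoxy-3-methyl-5-(2,4,6-tris(benzyloxy)-3-methylbenzyl)phenyl]propan-1-one | CCC(=O)c1c(O)c(C)c(OC)c(Cc2c(OCc3ccccc3)c(C)c(OCc3ccccc3)cc2OCc2ccccc2)c1O
A2 | alternative 1 | 4-methoxy-3-methyl-6-(2-oxobutyl)-5-[2,4,6-tris(benzyloxy)-3-methylbenzyl]pyran-2-one | CCC(=O)CC1=C(Cc2c(OCc3ccccc3)c(C)c(OCc3ccccc3)cc2OCc2ccccc2)C(OC)=C(C)C(=O)O1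
A3 | alternative 2 | 1-[2-ethoxy-6-hydroxy-4-methoxy-3-methyl-5-(2,4,6-tris(benzyloxy)-3-methylbenzyl)phenyl]propan-1-one | CCOc1c(C)c(OC)c(Cc2c(OCc3ccccc3)c(C)c(OCc3ccccc3)cc2OCc2ccccc2)c(O)c1C(=O)CC
A4 | alternative 2 | 1,3-dimethoxy-2-[2,4,6-tris(benzyloxy)-3-methylbenzyl]-1-(trimethylsiloxy)penta-1,3-diene (mixture of double-bond isomers) | CC=C(OC)C(Cc1c(OCc2ccccc2)c(C)c(OCc2ccccc2)cc1OCc1ccccc1)=C(OC)O[Si](C)(C)C
A5 | alternative 2 | 1-ethoxypent-1-yn-3-one | CCOC#CC(=O)CC
A6 | alternative 3 | 1-{2,4,6-tris(benzyloxy)-3-[2,4-bis(benzyloxy)-6-methoxy-5-methyl-3-propanoylbenzyl]-5-methylphenyl}butan-1-one | CCCC(=O)c1c(OCc2ccccc2)c(C)c(OCc2ccccc2)c(Cc2c(OCc3ccccc3)c(C(=O)CC)c(OCc3ccccc3)c(C)c2OC)c1OCc1ccccc1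
A7 | alternative 3 | 1-[2,6-bis(benzyloxy)-4-methoxy-3-methyl-5-(2,4,6-tris(benzyloxy)-3-iodo-5-methylbenzyl)phenyl]propan-1-one | CCC(=O)c1c(OCc2ccccc2)c(C)c(OC)c(Cc2c(OCc3ccccc3)c(I)c(OCc3ccccc3)c(C)c2OCc2ccccc2)c1OCc1ccccc1
A8 | alternative 3 | B-propyl-9-borabicyclo[3.3.1]nonane | CCCB1C2CCCC1CCC2
A9 | alternative 3 | carbon monoxide | [C-]#[O+]
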